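**Plan**

1. Retrosynthesis: after removal of four MOM ethers, ring C is opened in one stroke at O1–C8a, C4–C4a and O1–C2, which leaves 3,5-bis(MOM-oxy)benzyne (from ortho-silylaryl triflate 9) and arylpropiolic acid 28.
2. This is possible because in ring A the carbons C8a (bearing O1) and C4a (bearing C4) are neighbours, i.e. the two carbons of an aryne, and the C5 oxygen next to C4a polarises that aryne so that oxygen goes to C8a and the acyl carbon to C4a.
3. Acid 28 is cut at the alkyne–CO2H bond, at the two benzylic C–C bonds flanking the 4′-oxygen (prenyl bromide; C3 of a glycidate) and at the isopropenyl carbon (ester → methyl ketone → alkene).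
4. Forward: triflate 9 from phloroglucinol (steps 1–4); ring B acid 28 from 3,5-dibromo-4-hydroxybenzaldehyde by two successive bromine–metal exchanges (steps 5–14); ring C closes in step 15; step 16 frees the four hydroxyls.
5. Stereochemistry: the single (R) carbinol centre comes from methyl (R)-glycidate; its C–O bond is never broken, and its priority order (O > carbonyl or isopropenyl carbon > CH2Ar > H) stays the same, so it is (R) throughout.

Key step: step 15

Remark: 3,5-dibromo-4-hydroxybenzaldehyde (the dibromination product of 4-hydroxybenzaldehyde) is taken as a purchased starting material.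

**Route**

Step 1
Reactants: 1 phloroglucinol
Product: 2 3,5-bis(methoxymethoxy)phenol
Conditions: MOMCl (2.0 equiv), i-Pr2NEt (2.5 equiv), DMF–CH2Cl2, 0 °C → rt; chromatography, mono- and tris-ethers recycled
Reagents that add atoms: chloromethyl methyl ether, COCCl
Why: Williamson-type O-alkylation of the symmetric triol with two equivalents of MOMCl should stop mainly at the bis-ether, which is separable by chromatography from the mono- and tris-ethers.

Step 2
Reactants: 2 3,5-bis(methoxymethoxy)phenol
Product: 3 3,5-bis(methoxymethoxy)phenyl N-(propan-2-yl)carbamate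
Conditions: i-PrNCO (1.3 equiv), Et3N (0.2 equiv), CH2Cl2, rt
Reagents that add atoms: isopropyl isocyanate, CC(C)N=C=O
Why: Amine-catalysed addition of the remaining phenol to the isocyanate (carbamoylation) should install the N–H carbamate that later serves as a removable ortho-directing group.

Step 3
Reactants: 3 3,5-bis(methoxymethoxy)phenyl N-(propan-2-yl)carbamate
Product: 7 3,5-bis(methoxymethoxy)-2-(trimethylsilyl)phenyl N-(propan-2-yl)carbamate, via N-silyl carbamate 4 (not isolated), via aryllithium 5 (not isolated), via bis-silyl carbamate 6 (not isolated)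
Conditions: TBSOTf (1.1 equiv), TMEDA (1.1 equiv), Et2O, 0 °C → rt; then TMEDA (2 equiv), n-BuLi (2.1 equiv), −78 °C; TMSCl (3 equiv), −78 °C → rt; 10% aq. citric acid, 0 °C
Reagents that add atoms: chlorotrimethylsilane, C[Si](C)(C)Cl
Why: In this directed ortho-metalation the in situ N-silylated carbamate, a stronger director than OMOM, should steer n-BuLi to C2 (equivalent to C6), the position it shares with one OMOM group, rather than to C4 between the two weaker OMOM directors, and TMSCl traps the aryllithium at −78 °C before an anionic Fries shift can start, the N–Si bond being hydrolysed on work-up.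

Step 4
Reactants: 7 3,5-bis(methoxymethoxy)-2-(trimethylsilyl)phenyl N-(propan-2-yl)carbamate
Product: 9 3,5-bis(methoxymethoxy)-2-(trimethylsilyl)phenyl trifluoromethanesulfonate, via silylphenol 8 (not isolated)
Conditions: Et2NH (1.3 equiv), DBU (1.5 equiv), MeCN, 40 °C; then PhNTf2 (1.5 equiv), rt
Reagents that add atoms: N-phenylbis(trifluoromethanesulfonimide), O=S(=O)(N(c1ccccc1)S(=O)(=O)C(F)(F)F)C(F)(F)F
Why: The N–H carbamate should fragment by an E1cB elimination to the phenoxide and isopropyl isocyanate (scavenged by Et2NH), and the phenoxide is then O-sulfonylated by PhNTf2 in the same pot (triflation) under conditions that leave the two acetals and the C–Si bond alone.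

Step 5
Reactants: 10 3,5-dibromo-4-hydroxybenzaldehyde
Product: 11 3,5-dibromo-4-(methoxymethoxy)benzaldehyde
Conditions: MOMCl (1.5 equiv), i-Pr2NEt (2 equiv), CH2Cl2, 0 °C → rt
Reagents that add atoms: chloromethyl methyl ether, COCCl
Why: O-alkylation of the acidic, doubly ortho-brominated phenol with MOMCl (acetal ether formation) should be straightforward and gives an ether that tolerates the organometallic steps and the hot fluoride ahead.

Step 6
Reactants: 11 3,5-dibromo-4-(methoxymethoxy)benzaldehyde
Product: 12 1,3-dibromo-5-ethynyl-2-(methoxymethoxy)benzene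
Conditions: dimethyl (1-diazo-2-oxopropyl)phosphonate (1.3 equiv), K2CO3 (2 equiv), MeOH, 0 °C → rt
Reagents that add atoms: dimethyl (1-diazo-2-oxopropyl)phosphonate, CC(=O)C(=[N+]=[N-])P(=O)(OC)OC
Why: The Ohira–Bestmann variant of the Seyferth–Gilbert homologation should turn the non-enolisable aldehyde into the terminal alkyne with K2CO3 in methanol, conditions to which the aryl bromides and the MOM ether are inert.

Step 7
Reactants: 12 1,3-dibromo-5-ethynyl-2-(methoxymethoxy)benzene
Product: 14 {[3,5-dibromo-4-(methoxymethoxy)phenyl]ethynyl}tri(propan-2-yl)silane, via lithium acetylide 13 (not isolated)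
Conditions: LiN(SiMe3)2 (1.1 equiv), THF, −78 °C; TIPSOTf (1.2 equiv), −78 → 0 °C
Reagents that add atoms: triisopropylsilyl trifluoromethanesulfonate, CC(C)[Si](OS(=O)(=O)C(F)(F)F)(C(C)C)C(C)C
Why: LiN(SiMe3)2 should deprotonate only the terminal alkyne (an amide base does not undergo bromine–lithium exchange), and C-silylation of the acetylide with TIPSOTf masks the acidic C–H for the organometallic steps that follow.

Step 8
Reactants: 14 {[3,5-dibromo-4-(methoxymethoxy)phenyl]ethynyl}tri(propan-2-yl)silane; 15 prenyl bromide (1-bromo-3-methylbut-2-ene)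
Product: 18 {[3-bromo-4-(methoxymethoxy)-5-(3-methylbut-2-en-1-yl)phenyl]ethynyl}tri(propan-2-yl)silane, via aryllithium 16 (not isolated), via arylcopper 17 (not isolated)
Conditions: n-BuLi (1.05 equiv), THF, −78 °C; CuBr·SMe2 (1.0 equiv), −78 → −40 °C; 15 (1.3 equiv), −40 → 0 °C
Reagents that add atoms: none
Why: Bromine–lithium exchange should take place once at the two equivalent bromines (the aryllithium is stabilised by the ortho OMOM group and does not exchange again at −78 °C), and after transmetalation the arylcopper should displace bromide at the unhindered CH2 of prenyl bromide (copper-mediated allylic substitution, SN2 rather than SN2′ because the γ-carbon is fully substituted) to give the linear prenyl group.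

Step 9
Reactants: 18 {[3-bromo-4-(methoxymethoxy)-5-(3-methylbut-2-en-1-yl)phenyl]ethynyl}tri(propan-2-yl)silane; 19 methyl (R)-glycidate [methyl (2R)-oxirane-2-carboxylate]
Product: 21 methyl (2R)-2-hydroxy-3-{2-(methoxymethoxy)-3-(3-methylbut-2-en-1-yl)-5-[(triisopropylsilyl)ethynyl]phenyl}propanoate, via aryl Grignard reagent 20 (not isolated)
Conditions: Mg turnings (I2-activated), THF, 45 °C; then CuI (10 mol%), −40 °C; 19 (1.3 equiv), −40 → −20 °C; aq. NH4Cl
Reagents that add atoms: none
Why: Copper-catalysed opening of the epoxide by the aryl Grignard reagent should take place at the unsubstituted C3 of the glycidate faster than addition to the ester at −40 °C, and since C2 is not a reacting centre its configuration passes unchanged into 21 as (R).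

Step 10
Reactants: 21 methyl (2R)-2-hydroxy-3-{2-(methoxymethoxy)-3-(3-methylbut-2-en-1-yl)-5-[(triisopropylsilyl)ethynyl]phenyl}propanoate
Product: 22 methyl (2R)-2-(methoxymethoxy)-3-{2-(methoxymethoxy)-3-(3-methylbut-2-en-1-yl)-5-[(triisopropylsilyl)ethynyl]phenyl}propanoate
Conditions: MOMCl (3 equiv), i-Pr2NEt (4 equiv), Bu4NI (0.1 equiv), CH2Cl2, 0 → 35 °C
Reagents that add atoms: chloromethyl methyl ether, COCCl
Why: MOM ether formation with MOMCl and a hindered amine base should protect the secondary alcohol without enolising the α-alkoxy ester, so the (R) centre is retained.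

Step 11
Reactants: 22 methyl (2R)-2-(methoxymethoxy)-3-{2-(methoxymethoxy)-3-(3-methylbut-2-en-1-yl)-5-[(triisopropylsilyl)ethynyl]phenyl}propanoate
Product: 24 (3R)-3-(methoxymethoxy)-4-{2-(methoxymethoxy)-3-(3-methylbut-2-en-1-yl)-5-[(triisopropylsilyl)ethynyl]phenyl}butan-2-one, via Weinreb amide 23 (not isolated)
Conditions: MeNHOMe·HCl (1.5 equiv), i-PrMgCl (3.0 equiv), THF, −20 °C; then MeMgBr (3 equiv), −20 → 0 °C; aq. NH4Cl
Reagents that add atoms: methylmagnesium bromide, C[Mg]Br
Why: In this one-pot Weinreb ketone synthesis the magnesium amide made from MeNHOMe·HCl and i-PrMgCl should convert the ester into amide 23, and MeMgBr then adds only once because the chelated tetrahedral adduct persists until work-up, neither reagent enolising the α-alkoxy carbonyl at −20 to 0 °C.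

Step 12
Reactants: 24 (3R)-3-(methoxymethoxy)-4-{2-(methoxymethoxy)-3-(3-methylbut-2-en-1-yl)-5-[(triisopropylsilyl)ethynyl]phenyl}butan-2-one
Product: 25 {[4-(methoxymethoxy)-3-[(2R)-2-(methoxymethoxy)-3-methylbut-3-en-1-yl]-5-(3-methylbut-2-en-1-yl)phenyl]ethynyl}tri(propan-2-yl)silane
Conditions: Ph3PCH3Br (1.5 equiv), KN(SiMe3)2 (1.4 equiv), THF, 0 °C; then 24, −78 → 0 °C
Reagents that add atoms: methyltriphenylphosphonium bromide, C[P+](c1ccccc1)(c1ccccc1)c1ccccc1.[Br-]
Why: Wittig methylenation with the ylide made from a slight excess of phosphonium salt over KN(SiMe3)2 should build the 1,1-disubstituted alkene at a defined position, carbonyl addition at low temperature being faster than enolisation of the α-alkoxy ketone so that the (R) centre survives.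

Step 13
Reactants: 25 {[4-(methoxymethoxy)-3-[(2R)-2-(methoxymethoxy)-3-methylbut-3-en-1-yl]-5-(3-methylbut-2-en-1-yl)phenyl]ethynyl}tri(propan-2-yl)silane
Product: 26 5-ethynyl-2-(methoxymethoxy)-1-[(2R)-2-(methoxymethoxy)-3-methylbut-3-en-1-yl]-3-(3-methylbut-2-en-1-yl)benzene
Conditions: Bu4NF (1.2 equiv), THF, 0 °C → rt
Reagents that add atoms: none
Why: Fluoride-mediated protodesilylation should cleave the alkynyl C–Si bond selectively, the MOM ethers and both alkenes being inert to Bu4NF.

Step 14
Reactants: 26 5-ethynyl-2-(methoxymethoxy)-1-[(2R)-2-(methoxymethoxy)-3-methylbut-3-en-1-yl]-3-(3-methylbut-2-en-1-yl)benzene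
Product: 28 3-{4-(methoxymethoxy)-3-[(2R)-2-(methoxymethoxy)-3-methylbut-3-en-1-yl]-5-(3-methylbut-2-en-1-yl)phenyl}prop-2-ynoic acid, via lithium acetylide 27 (not isolated)
Conditions: n-BuLi (1.1 equiv), THF, −78 °C; CO2 (dry gas), −78 → 0 °C; cold 1 M HCl to pH 3, immediate extraction
Reagents that add atoms: carbon dioxide, O=C=O
Why: Deprotonation of the terminal alkyne by n-BuLi and carboxylation of the lithium acetylide with CO2 should give the propiolic acid, ring metalation being excluded because both positions ortho to the aryl OMOM group are substituted.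

Step 15
Reactants: 28 3-{4-(methoxymethoxy)-3-[(2R)-2-(methoxymethoxy)-3-methylbut-3-en-1-yl]-5-(3-methylbut-2-en-1-yl)phenyl}prop-2-ynoic acid; 9 3,5-bis(methoxymethoxy)-2-(trimethylsilyl)phenyl trifluoromethanesulfonate
Product: 32 5,7-bis(methoxymethoxy)-2-{4-(methoxymethoxy)-3-[(2R)-2-(methoxymethoxy)-3-methylbut-3-en-1-yl]-5-(3-methylbut-2-en-1-yl)phenyl}-4H-chromen-4-one, via cesium carboxylate 29 (not isolated), via aryne 30 (not isolated), via ynone phenoxide 31 (not isolated)
Conditions: 9 (1.5 equiv), CsF (4 equiv), THF, 110 °C, sealed tube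
Reagents that add atoms: none
Why: Fluoride removes the silyl group of 9 and triflate leaves, giving aryne 30, while fluoride also converts acid 28 into carboxylate 29, whose oxygen should add to the aryne carbon remote from the flanking OMOM group (the future C8a) so that the aryl anion develops at the future C4a, where the adjacent C–O bond stabilises it. That anion attacks the ester carbonyl through a four-membered adduct that opens to the 2-acylphenoxide 31, an anionic Fries-type acyl shift that forms C4a–C4. The closest known reaction type is the intermolecular C–O insertion of arynes into carboxylic acids to give ortho-hydroxyaryl ketones, including its use with 3-arylpropiolic acids to give flavones. Ring C, the only ring formed, then closes by 6-endo-dig oxa-Michael addition of the phenoxide to the β-carbon of the ynone (O1–C2), the C3 anion is protonated by the HF released when the acid was deprotonated, and no stereocentre is formed. The step needs regioselective aryne capture, acyl transfer instead of protonation to the aryl ester, and 6-endo instead of 5-exo closure: the first is secured by the oxygen substituent next to the aryne, the second by the hot aprotic medium, the third by the polarisation of the ynone toward its β-carbon. The MOM ethers, both alkenes and the remote (R) centre should be inert to CsF at this temperature.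

Step 16
Reactants: 32 5,7-bis(methoxymethoxy)-2-{4-(methoxymethoxy)-3-[(2R)-2-(methoxymethoxy)-3-methylbut-3-en-1-yl]-5-(3-methylbut-2-en-1-yl)phenyl}-4H-chromen-4-one
Product: 33 5,7-dihydroxy-2-{4-hydroxy-3-[(2R)-2-hydroxy-3-methylbut-3-en-1-yl]-5-(3-methylbut-2-en-1-yl)phenyl}-4H-chromen-4-one (CNP0357492.1)
Conditions: 3 M aq. HCl–MeOH–THF (1:4:1), 40 °C, stopped as soon as the last partly protected intermediate is consumed
Reagents that add atoms: none
Why: Acid-catalysed transacetalisation to methanol (methanolysis of the MOM ethers, giving dimethoxymethane) should free the three phenols and the secondary alcohol without touching the stereocentre, whose C–O bond is not broken, provided the acid is kept dilute and the temperature low so that the liberated 4′-phenol does not add to the flanking alkenes.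

**Compound list**

1 | phloroglucinol | Oc1cc(O)cc(O)c1 | starting material
2 | 3,5-bis(methoxymethoxy)phenol | COCOc1cc(O)cc(OCOC)c1 | intermediate
3 | 3,5-bis(methoxymethoxy)phenyl N-(propan-2-yl)carbamate | CC(C)NC(=O)Oc1cc(OCOC)cc(OCOC)c1 | intermediate
4 | 3,5-bis(methoxymethoxy)phenyl N-[tert-butyl(dimethyl)silyl]-N-(propan-2-yl)carbamate (not isolated) | CC(C)N([Si](C)(C)C(C)(C)C)C(=O)Oc1cc(OCOC)cc(OCOC)c1 | intermediate
5 | 2-lithio derivative of 4 (not isolated) | CC(C)N([Si](C)(C)C(C)(C)C)C(=O)Oc1cc(OCOC)cc(OCOC)c1[Li] | intermediate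
6 | 3,5-bis(methoxymethoxy)-2-(trimethylsilyl)phenyl N-[tert-butyl(dimethyl)silyl]-N-(propan-2-yl)carbamate (not isolated) | CC(C)N([Si](C)(C)C(C)(C)C)C(=O)Oc1cc(OCOC)cc(OCOC)c1[Si](C)(C)C | intermediate
7 | 3,5-bis(methoxymethoxy)-2-(trimethylsilyl)phenyl N-(propan-2-yl)carbamate | CC(C)NC(=O)Oc1cc(OCOC)cc(OCOC)c1[Si](C)(C)C | intermediate
8 | 3,5-bis(methoxymethoxy)-2-(trimethylsilyl)phenol (not isolated) | COCOc1cc(O)c([Si](C)(C)C)c(OCOC)c1 | intermediate
9 | 3,5-bis(methoxymethoxy)-2-(trimethylsilyl)phenyl trifluoromethanesulfonate | COCOc1cc(OCOC)c([Si](C)(C)C)c(OS(=O)(=O)C(F)(F)F)c1 | intermediate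
10 | 3,5-dibromo-4-hydroxybenzaldehyde | O=Cc1cc(Br)c(O)c(Br)c1 | starting material
11 | 3,5-dibromo-4-(methoxymethoxy)benzaldehyde | COCOc1c(Br)cc(C=O)cc1Br | intermediate
12 | 1,3-dibromo-5-ethynyl-2-(methoxymethoxy)benzene | C#Cc1cc(Br)c(OCOC)c(Br)c1 | intermediate
13 | lithium acetylide of 12 (not isolated) | [Li]C#Cc1cc(Br)c(OCOC)c(Br)c1 | intermediate
14 | {[3,5-dibromo-4-(methoxymethoxy)phenyl]ethynyl}tri(propan-2-yl)silane | COCOc1c(Br)cc(C#C[Si](C(C)C)(C(C)C)C(C)C)cc1Br | intermediate
15 | prenyl bromide (1-bromo-3-methylbut-2-ene) | CC(C)=CCBr | starting material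
16 | {3-bromo-2-(methoxymethoxy)-5-[(triisopropylsilyl)ethynyl]phenyl}lithium (not isolated) | [Li]c1cc(C#C[Si](C(C)C)(C(C)C)C(C)C)cc(Br)c1OCOC | intermediate
17 | {3-bromo-2-(methoxymethoxy)-5-[(triisopropylsilyl)ethynyl]phenyl}copper (not isolated) | [Cu]c1cc(C#C[Si](C(C)C)(C(C)C)C(C)C)cc(Br)c1OCOC | intermediate
18 | {[3-bromo-4-(methoxymethoxy)-5-(3-methylbut-2-en-1-yl)phenyl]ethynyl}tri(propan-2-yl)silane | COCOc1c(Br)cc(C#C[Si](C(C)C)(C(C)C)C(C)C)cc1CC=C(C)C | intermediate
19 | methyl (R)-glycidate [methyl (2R)-oxirane-2-carboxylate] | COC(=O)[C@H]1CO1 | starting material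
20 | {2-(methoxymethoxy)-3-(3-methylbut-2-en-1-yl)-5-[(triisopropylsilyl)ethynyl]phenyl}magnesium bromide (not isolated) | Br[Mg]c1cc(C#C[Si](C(C)C)(C(C)C)C(C)C)cc(CC=C(C)C)c1OCOC | intermediate
21 | methyl (2R)-2-hydroxy-3-{2-(methoxymethoxy)-3-(3-methylbut-2-en-1-yl)-5-[(triisopropylsilyl)ethynyl]phenyl}propanoate | COC(=O)[C@H](O)Cc1cc(C#C[Si](C(C)C)(C(C)C)C(C)C)cc(CC=C(C)C)c1OCOC | intermediate
22 | methyl (2R)-2-(methoxymethoxy)-3-{2-(methoxymethoxy)-3-(3-methylbut-2-en-1-yl)-5-[(triisopropylsilyl)ethynyl]phenyl}propanoate | COC(=O)[C@H](OCOC)Cc1cc(C#C[Si](C(C)C)(C(C)C)C(C)C)cc(CC=C(C)C)c1OCOC | intermediate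
23 | (2R)-N-methoxy-2-(methoxymethoxy)-N-methyl-3-{2-(methoxymethoxy)-3-(3-methylbut-2-en-1-yl)-5-[(triisopropylsilyl)ethynyl]phenyl}propanamide (not isolated) | CON(C)C(=O)[C@H](OCOC)Cc1cc(C#C[Si](C(C)C)(C(C)C)C(C)C)cc(CC=C(C)C)c1OCOC | intermediate
24 | (3R)-3-(methoxymethoxy)-4-{2-(methoxymethoxy)-3-(3-methylbut-2-en-1-yl)-5-[(triisopropylsilyl)ethynyl]phenyl}butan-2-one | CC(=O)[C@H](OCOC)Cc1cc(C#C[Si](C(C)C)(C(C)C)C(C)C)cc(CC=C(C)C)c1OCOC | intermediate
25 | {[4-(methoxymethoxy)-3-[(2R)-2-(methoxymethoxy)-3-methylbut-3-en-1-yl]-5-(3-methylbut-2-en-1-yl)phenyl]ethynyl}tri(propan-2-yl)silane | C=C(C)[C@H](OCOC)Cc1cc(C#C[Si](C(C)C)(C(C)C)C(C)C)cc(CC=C(C)C)c1OCOC | intermediate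
26 | 5-ethynyl-2-(methoxymethoxy)-1-[(2R)-2-(methoxymethoxy)-3-methylbut-3-en-1-yl]-3-(3-methylbut-2-en-1-yl)benzene | C=C(C)[C@H](OCOC)Cc1cc(C#C)cc(CC=C(C)C)c1OCOC | intermediate
27 | lithium acetylide of 26 (not isolated) | C=C(C)[C@H](OCOC)Cc1cc(C#C[Li])cc(CC=C(C)C)c1OCOC | intermediate
28 | 3-{4-(methoxymethoxy)-3-[(2R)-2-(methoxymethoxy)-3-methylbut-3-en-1-yl]-5-(3-methylbut-2-en-1-yl)phenyl}prop-2-ynoic acid | C=C(C)[C@H](OCOC)Cc1cc(C#CC(=O)O)cc(CC=C(C)C)c1OCOC | intermediate
29 | cesium salt of 28 (not isolated) | C=C(C)[C@H](OCOC)Cc1cc(C#CC(=O)[O-])cc(CC=C(C)C)c1OCOC.[Cs+] | intermediate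
30 | 3,5-bis(methoxymethoxy)benzyne, formal triple bond between the former C–OTf and C–Si carbons (not isolated) | COCOC1=CC(OCOC)=CC#C1 | intermediate
31 | cesium 2-(3-arylprop-2-ynoyl)-3,5-bis(methoxymethoxy)phenoxide, aryl = the ring B unit of 28 (not isolated) | C=C(C)[C@H](OCOC)Cc1cc(C#CC(=O)c2c([O-])cc(OCOC)cc2OCOC)cc(CC=C(C)C)c1OCOC.[Cs+] | intermediate
32 | 5,7-bis(methoxymethoxy)-2-{4-(methoxymethoxy)-3-[(2R)-2-(methoxymethoxy)-3-methylbut-3-en-1-yl]-5-(3-methylbut-2-en-1-yl)phenyl}-4H-chromen-4-one | C=C(C)[C@H](OCOC)Cc1cc(-c2cc(=O)c3c(OCOC)cc(OCOC)cc3o2)cc(CC=C(C)C)c1OCOC | intermediate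
33 | 5,7-dihydroxy-2-{4-hydroxy-3-[(2R)-2-hydroxy-3-methylbut-3-en-1-yl]-5-(3-methylbut-2-en-1-yl)phenyl}-4H-chromen-4-one | C=C(C)[C@H](O)Cc1cc(-c2cc(=O)c3c(O)cc(O)cc3o2)cc(CC=C(C)C)c1O | target

**Count and risks**

Total steps: 16. Longest linear sequence: 12 steps (10 → 33, steps 5–16); the aryne branch (steps 1–4) joins at step 15.

Steps most likely to fail:

Step 15. The aryl anion may pick up a proton before the acyl shift, so that the reaction stops at the aryl ester. Carboxylate addition to the aryne may also lose regiocontrol, or the propiolate may decarboxylate at the temperature the acyl shift needs. The fallback is a palladium-catalysed carbonylative annulation that forms the same C4a–C4 and O1–C2 bonds from an ortho-iodophenol, a terminal alkyne and CO. It sets out from carbamate 3 and alkyne 26 and comes back at 32. Carbamate 3 is N-silylated and lithiated as in step 3 (through 4 and 5), but the aryllithium is quenched with I2 to give 2-iodo-3,5-bis(methoxymethoxy)phenyl N-[tert-butyl(dimethyl)silyl]-N-(propan-2-yl)carbamate F1. On aqueous work-up this loses the N-silyl group to give 2-iodo-3,5-bis(methoxymethoxy)phenyl N-(propan-2-yl)carbamate F2. Et2NH and DBU in MeCN then release 2-iodo-3,5-bis(methoxymethoxy)phenol F3. Heating F3 and 26 with PdCl2(dppf) in Et2NH under CO (carbonylative Sonogashira coupling) should give 1-[2-hydroxy-4,6-bis(methoxymethoxy)phenyl]-3-{4-(methoxymethoxy)-3-[(2R)-2-(methoxymethoxy)-3-methylbut-3-en-1-yl]-5-(3-methylbut-2-en-1-yl)phenyl}prop-2-yn-1-one F4, which cyclises in the amine medium by 6-endo addition to 32.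

Step 16. Once the 4′-phenol is free, the acid may add it across the flanking isopropenyl or prenyl double bond (chroman formation), or ionise the allylic carbinol, before the slower secondary alkyl MOM ether has gone. The fallback transfers the four acetals to a thiol under Lewis acid activation instead of solvolysing them with protic acid. It sets out from 32 and comes back at 33: 32 is treated with ZnBr2 and propane-1-thiol in CH2Cl2 at 0 °C for a few minutes and quenched with aqueous NaHCO3. No new isolable compound lies on the way.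

Step 12. The basic ylide may enolise the α-alkoxy ketone and erode the enantiomeric purity, or the hindered ketone may be methylenated only slowly. The fallback avoids any enolisable ketone; it sets out from ester 22 and comes back at 25. Ester 22 is treated with excess MeMgBr (THF, 0 °C) to give (3R)-3-(methoxymethoxy)-2-methyl-4-{2-(methoxymethoxy)-3-(3-methylbut-2-en-1-yl)-5-[(triisopropylsilyl)ethynyl]phenyl}butan-2-ol F5. Dehydration of F5 with the Burgess reagent (toluene, 50 °C, syn-elimination) should go toward a methyl group, favoured statistically and electronically over the hydrogen on the oxygen-bearing carbon, to give 25.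

Further compounds
F1 | step 15 | 2-iodo-3,5-bis(methoxymethoxy)phenyl N-[tert-butyl(dimethyl)silyl]-N-(propan-2-yl)carbamate | CC(C)N([Si](C)(C)C(C)(C)C)C(=O)Oc1cc(OCOC)cc(OCOC)c1I
F2 | step 15 | 2-iodo-3,5-bis(methoxymethoxy)phenyl N-(propan-2-yl)carbamate | CC(C)NC(=O)Oc1cc(OCOC)cc(OCOC)c1I
F3 | step 15 | 2-iodo-3,5-bis(methoxymethoxy)phenol | COCOc1cc(O)c(I)c(OCOC)c1
F4 | step 15 | 1-[2-hydroxy-4,6-bis(methoxymethoxy)phenyl]-3-{4-(methoxymethoxy)-3-[(2R)-2-(methoxymethoxy)-3-methylbut-3-en-1-yl]-5-(3-methylbut-2-en-1-yl)phenyl}prop-2-yn-1-one | C=C(C)[C@H](OCOC)Cc1cc(C#CC(=O)c2c(O)cc(OCOC)cc2OCOC)cc(CC=C(C)C)c1OCOC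
F0 | step 16 | none | none
F5 | step 12 | (3R)-3-(methoxymethoxy)-2-methyl-4-{2-(methoxymethoxy)-3-(3-methylbut-2-en-1-yl)-5-[(triisopropylsilyl)ethynyl]phenyl}butan-2-ol | CC(C)(O)[C@H](OCOC)Cc1cc(C#C[Si](C(C)C)(C(C)C)C(C)C)cc(CC=C(C)C)c1OCOC
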